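I was to read the flask at 4.0 min, so I wanted a clock for that moment, set by the charges.

solid substrate 0.16 M; partner 0.480 M; protic impurity 0.160 M; time 4.0 min

* amount of target and solid product together at 4.0 min, in percent of the solid substrate charged
* concentration of dissolved substrate in solution at 4.0 min, in percent of saturation

    solid substrate ⇌ dissolved substrate, rate k1*(cs1 - [dissolved substrate]) while solid is left; crystals form when [dissolved substrate] > cs1 (cs1 = 0.081 M, k1 = 0.048 s⁻¹)
    dissolved substrate + partner → target (k2 = 0.013 M⁻¹ s⁻¹)
    solid product ⇌ target, rate k3*(cs3 - [target]) while solid is left; crystals form when [target] > cs3 (cs3 = 10 mM, k3 = 1.1 s⁻¹)
    2 partner → homo dimer (k4 = 0.0013 M⁻¹ s⁻¹)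
    solid substrate + protic impurity → quenched substrate (k5 = 0.089 M⁻¹ s⁻¹)

- target is meant together with its solid product
- for a step with 2 of a species take k times the square, and two of it per event
- solid, in amounts per volume of the solution: solid substrate, solid product
- at the start none of the solid substrate is in solution
- dissolved substrate means what is dissolved; the solid is not counted in it
- run time (flask): 4.0 min

At the start, solid substrate met protic impurity at 0.00228 M s⁻¹ and dissolved at 0.00389 M s⁻¹, so the quench ran slower yet took a share of 36.9 %. That share belongs to the start, and I carried it through the run of the flask as an assumption, although dissolving goes with [dissolved substrate], which partner drains, so I did not apply it to the neighbour with 1.2 M of partner.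

The two flasks had to part at the coupling. With [partner] as charged, dissolved substrate in the flask had a pseudo-first-order half-life of 1.9 min, but that comparison drifts as partner dimerises, with a first half-life of 13.4 min in the flask and 5.34 min in the neighbour. So I counted the turns, meaning k2 times [partner] summed over the run, with [partner] falling by dimerisation: 1.31 for the flask and 2.79 for the neighbour. Dissolved substrate should survive as exp(−turns). The neighbour had 2.50 times the partner but 2.13 times the turns, a smaller gain since its partner dimerises faster. For the flask I reckoned a yield of 46.0 % and a saturation of 33.6 %.

The forecast said 43 % and 46 %, lower on yield and higher on saturation than mine, holding that “After that the dissolved substrate is no longer replenished and decays slowly with the partner”.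

The simulation gave 42.4 % and 47.7 %, with 33.4 % of the charge turned into quenched substrate by 4.0 min. Read from the flask, the logarithm of target plus dissolved substrate over dissolved substrate came to 1.01 turns against my 1.31, a ratio of 0.774. The neighbour with 1.2 M of partner ended with 62.5 % of target and read 2.21 turns against my 2.79, a ratio of 0.792.

Its constants are made up; what happens was integrated by code.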